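**Target:** methyl 3-chloro-4-[(3-chloro-5-formyl-4,6-dihydroxy-2-methylbenzoyl)oxy]-6-hydroxy-2,5-dimethylbenzoate (17)

## The problem

The target is a depside: two hexasubstituted benzene rings joined by an aryl ester between the carboxyl carbon on C1' of ring A and the oxygen on C4 of ring B. Ring B carries CO2Me (C1), CH3 (C2), Cl (C3), the acyloxy group (C4), CH3 (C5) and OH (C6). Ring A carries the ester carbonyl (C1'), CH3 (C2'), Cl (C3'), OH (C4'), CHO (C5') and OH (C6'). There is no stereocenter, so the problem is purely regiochemical: twelve ring positions must each receive the right substituent, with one chlorine on each ring. The linking ester is flanked by two ortho substituents on the acyl side (C2' CH3, C6' O) and two on the phenol side (C3 Cl, C5 CH3), so joining the finished halves means an esterification between two hindered partners. The aldehyde at C5', the aryl ester (open to hydrolysis, transesterification and acyl transfer), the methyl ester and the two aryl chlorides exclude strong nucleophiles, strong aqueous base and hydrogenolysis late in the route. The enabling feature is that ring B is a resorcinol monoester: the free hydroxyl at C6 and the acylated oxygen at C4 are meta to each other across C5, with the ester-bearing C1 next to the hydroxyl. A carbonylative [5+1] benzannulation of a 3-acyloxy-1,4-enyne writes exactly this pattern (CO becomes C6, the alkyne carbons C5 and C4, the carbinol carbon C3, the alkene carbons C2 and C1). The ester can therefore be made on an unhindered secondary alcohol and carried onto C4 as the ring forms.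

## Retrosynthesis

**17 to 16 (two O–CH3 bonds).** The two ring A hydroxyls are masked as methyl ethers. Methyl is chosen because it comes with the purchased arene 1 and survives butyllithium, electrophilic halogenation, palladium carbonylation, acid chloride formation, rhodium under CO and SO2Cl2. Benzyl ethers would invite a hydrogenolysis that the aryl chlorides and the aldehyde forbid, and acetal ethers would not survive the HCl released in steps 6 and 8. Both ethers of 16 sit ortho to a carbonyl group (C4'–OMe next to CHO; C6'–OMe between CHO and the ester carbonyl), which is the arrangement that BCl3 cleaves by chelation. The forward step must remove both without touching the two esters.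

**16 to 15 (C3–Cl).** The ring B chlorine is put on last among the skeletal substituents. In 15, C3 is the only aromatic C–H of the molecule (ring A has none) and it is para to the C6 hydroxyl. The chlorine cannot be carried through the ring construction, because C3 derives from the carbinol carbon, which must bear hydrogen and oxygen. The forward step is a mono-chlorination with no regiochemical choice.

**15 to 12 and 6 (C4–O, C5–C6, C6–C1; the strategic cut).** Ring B is opened to the racemic 3-acyloxy-1,4-enyne 12 and carbon monoxide 6. The neighbouring cut, the ester bond between a finished ring A acid and a finished ring B phenol, is shorter, but it asks a doubly ortho-substituted acyl donor to meet a doubly ortho-substituted phenol. The chosen cut builds ring B from a seven-carbon chain and one CO, places CO2Me, both methyl groups and both oxygens correctly from the connectivity of 12, and moves the ester from a secondary carbinol to C4 in the same event. The weak point is known: enynes of this class with an alkyl-capped alkyne normally undergo 1,3-acyloxy shift and [4+1] carbonylation to cyclopentenones, and the benzannulation is established for terminal alkynes. A terminal alkyne would restore precedent but leave C5 unsubstituted; C-methylation between two oxygen substituents, beside a free C3, would cost at least two steps and add its own regiochemical risk. The methyl group is therefore carried in the alkyne and the risk is taken in the key step. It is supported by CO pressure, by the irreversible aromatisation as a sink, and by a short fallback of known chemistry that rejoins the route at 15.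

**12 to 7 (as chloride 11) and 10 (ester C(=O)–O).** The ester is disconnected at the carbinol oxygen. The alcohol 10 is secondary and unhindered, so only the acyl partner is congested, and a DMAP-catalysed acylation by acid chloride 11 is sufficient. The forward step must avoid base-induced isomerisation of the doubly activated carbinol C–H.

**10 to 8 and 9 (carbinol–alkyne C–C).** Addition of 1-propynylmagnesium bromide 9 to the aldehyde of 8 gives the whole ring B carbon chain in one step. The E geometry of 8 is retained; it prevents lactonisation of the alkoxide and later places CO2Me on the outside of the closing triene. Chemoselectivity for the aldehyde over the conjugated ester is required.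

**7 to 5 and 6 (C1'–CO2H), then 5 to 4 (C–I), 4 to 3 (C–Cl).** The carboxyl group is introduced by palladium hydroxycarbonylation of iodide 5, because the free aldehyde excludes halogen–metal exchange and CO2. Aldehyde 3 is symmetrical, with two equivalent free positions, so chlorination to 4 and iodination of the one remaining position to 5 raise no regiochemical question.

**3 to 1 via 2 (C5'–CHO).** Directed lithiation of 3,5-dimethoxytoluene 1 between the two methoxy groups gives aryllithium 2, and formylation puts the aldehyde at the only position flanked by both oxygens. Electrophilic formylation would go ortho to the methyl group instead.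

## Roads not taken

**Alternative 1: aryne insertion into DMF.** The cut is at C4'–O and C5'–CHO of ring A, traced to a C4'–C5' aryne. Fluoride acting on silyl triflate A2 would generate the aryne. The DMF oxygen adds to C4', the aryne carbon remote from the methoxy group, and the formyl carbon to C5'; hydrolysis gives the ortho-hydroxy aldehyde A1. The merits are a predictable regiochemistry and a free C4' hydroxyl, so that only one ether would remain to be cleaved at the end. In that respect it is better than the chosen plan, which has to rely on a double chelation-assisted demethylation in step 9. The weak points are that A2 is itself a pentasubstituted arene needing several steps, and that the step solves only the oxygen–formyl pair of ring A. The chosen route obtains that pair in one directed lithiation of symmetrical 1. The hindered ester linkage and ring B are left untouched by this road, and the free phenol of A1 would have to be masked again before acid activation.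

**Alternative 2: three-component palladium carbonylative esterification.** The cut is at C1'–C(=O) and C(=O)–O. Iodide 5, CO and the 4-hydroxyl of the ring B phenol A4 would combine on palladium to give A3, which has the structure of 16. This road is more convergent and shorter, since A4 is one chlorination away from a purchasable phenol, and aryloxycarbonylation of aryl iodides is a known reaction class. On step count and on precedent it is at least as good as the chosen plan. Its weak point is the union itself: a di-ortho-substituted aroylpalladium must be captured by a phenoxide flanked by Cl and CH3, so C–O bond formation is slow and reduction of the iodide or diaryl ether formation can take over. The chosen plan sets against it that the ester is formed at an unhindered secondary alcohol and is transposed intramolecularly, and that ring B is assembled with its substituents fixed by connectivity.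

**Alternative 3: biomimetic tetraketide aldol aromatisation.** The cut is at C1'–C2' of ring A. The ring B aryl 3,5,7-trioxooctanoate A6 would undergo aldol addition of C2 to the C7 ketone, dehydration and enolisation to give the orsellinate depside A5. The ester would be made with an unhindered aliphatic acyl donor, which answers the hindrance problem as well as the chosen plan does, and the ring closure follows the biosynthetic logic. The weak points are two. An aryl ester of a triketo acid has a good phenoxide leaving group, so lactonisation to a 4-hydroxy-2-pyrone with loss of ring B competes with the aldol. A5 still lacks the C5' aldehyde and the C3' chlorine, which must be introduced at two similarly activated positions of a free resorcinol. The chosen plan fixes all six ring A substituents before the union on a symmetrical precursor, and pays for this with a longer ring A sequence.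

Key step: step 7

Assumption: aldehyde 8 is purchased as the pure E isomer. The carbinol stereocenter of 10 and 12 is racemic and is destroyed in step 7, so no stereocontrol is needed anywhere.

## Route

Step 1
Reactants: 1 3,5-dimethoxytoluene
Product: 3 2,6-dimethoxy-4-methylbenzaldehyde, via aryllithium 2 (not isolated)
Conditions: n-BuLi, TMEDA, THF, 0 °C to rt; then DMF, 0 °C to rt; aq NH4Cl
Reagents that add atoms: N,N-dimethylformamide, CN(C)C=O
Why: Directed ortho-lithiation occurs at the position flanked by both methoxy groups, and the aryllithium is formylated by DMF; the position is fixed by the double coordination, so the aldehyde lands where C5' must be.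

Step 2
Reactants: 3 2,6-dimethoxy-4-methylbenzaldehyde
Product: 4 3-chloro-2,6-dimethoxy-4-methylbenzaldehyde
Conditions: NCS (1.05 equiv), MeCN, 60 °C
Reagents that add atoms: N-chlorosuccinimide, O=C1CCC(=O)N1Cl
Why: Electrophilic aromatic chlorination; the two free positions of symmetrical 3 are equivalent (each ortho to one OMe, para to the other, meta to CHO), and the first chlorine deactivates the ring towards a second.

Step 3
Reactants: 4 3-chloro-2,6-dimethoxy-4-methylbenzaldehyde
Product: 5 3-chloro-5-iodo-2,6-dimethoxy-4-methylbenzaldehyde
Conditions: NIS (1.1 equiv), CF3CO2H, MeCN, rt
Reagents that add atoms: N-iodosuccinimide, O=C1CCC(=O)N1I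
Why: Acid-activated electrophilic iodination at the single remaining ring C–H, which is still activated by an ortho and a para methoxy group; no regiochemical alternative exists.

Step 4
Reactants: 5 3-chloro-5-iodo-2,6-dimethoxy-4-methylbenzaldehyde; 6 carbon monoxide
Product: 7 3-chloro-5-formyl-4,6-dimethoxy-2-methylbenzoic acid
Conditions: Pd(OAc)2 (5 mol%), Xantphos, CO (1 atm), Et3N, DMF/H2O, 80 °C; then aq HCl
Reagents that add atoms: water, O
Why: Palladium-catalysed hydroxycarbonylation: zerovalent palladium formed in situ inserts into the C–I bond only, CO insertion gives the aroylpalladium and water releases the acid. The aryl chloride and the non-enolisable aldehyde are spectators, and the aldehyde rules out the organometallic alternative.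

Step 5
Reactants: 8 methyl (E)-3-methyl-4-oxobut-2-enoate; 9 1-propynylmagnesium bromide
Product: 10 methyl (E)-4-hydroxy-3-methylhept-2-en-5-ynoate (racemic)
Conditions: THF, −78 °C; aq NH4Cl
Reagents that add atoms: none
Why: Chemoselective 1,2-addition of an alkynyl Grignard reagent to the aldehyde in the presence of the less electrophilic conjugated ester at low temperature. The new carbinol center is formed racemic, which is sufficient because it becomes sp2 in step 7, and the E alkene cannot lactonise.

Step 6
Reactants: 7 3-chloro-5-formyl-4,6-dimethoxy-2-methylbenzoic acid; 10 methyl (E)-4-hydroxy-3-methylhept-2-en-5-ynoate (racemic)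
Product: 12 methyl (E)-4-[(3-chloro-5-formyl-4,6-dimethoxy-2-methylbenzoyl)oxy]-3-methylhept-2-en-5-ynoate (racemic), via acid chloride 11 (not isolated)
Conditions: (COCl)2, cat. DMF, CH2Cl2, 0 °C to rt, concentrate; then 10, Et3N, DMAP (cat.), CH2Cl2, 0 °C to rt
Reagents that add atoms: none
Why: Acid chloride formation through the chloroiminium reagent, followed by DMAP-catalysed acyl transfer to an unhindered secondary alcohol. The congested ester bond is thus made where only one partner is hindered, and the aldehyde (meta to the carboxyl group) cannot form a cyclic pseudo-chloride.

Step 7
Reactants: 12 methyl (E)-4-[(3-chloro-5-formyl-4,6-dimethoxy-2-methylbenzoyl)oxy]-3-methylhept-2-en-5-ynoate (racemic); 6 carbon monoxide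
Product: 15 methyl 4-[(3-chloro-5-formyl-4,6-dimethoxy-2-methylbenzoyl)oxy]-6-hydroxy-2,5-dimethylbenzoate, via dienylketene 13 (not isolated), via cyclohexadienone tautomer 14 (not isolated)
Conditions: [RhCl(CO)2]2 (5 mol%), CO (10 atm), ClCH2CH2Cl, 60 °C
Reagents that add atoms: none
Why: Proposed new method: the closest known reaction is the [RhCl(CO)2]2-catalysed [5+1] carbonylative benzannulation of 3-acyloxy-1,4-enynes with a terminal alkyne, whereas alkyl-capped alkynes of this class are known to prefer 1,3-acyloxy shift and [4+1] carbonylation to cyclopentenones, so the 1,2-shift manifold is asked here of a methyl-capped alkyne. Monovalent rhodium binds the alkyne of 12, the aroyl carbonyl oxygen attacks the proximal alkyne carbon (5-exo) to give a dioxolenium ion, and its opening moves the ring A carboxylate from the carbinol carbon (future C3) to the future C4 and leaves a rhodium vinylcarbene at the methyl-bearing future C5. CO insertion at the carbene carbon forms C5–C6 and the dienylketene 13; thermal disrotatory 6π electrocyclisation joins C6 to the enoate α-carbon C1 and closes the six-membered ring B as dienone 14, which tautomerises irreversibly to phenol 15 (equivalently, CO insertion into a rhodacyclohexadiene and reductive elimination). No stereocenter persists: the carbinol carbon of 12 becomes sp2 and the sp3 C1 of 14 is lost on enolisation. The selectivity needed is 1,2- over 1,3-acyloxy shift, and three features argue for it: the 1,3-shift to the allenyl ester is expected to be reversible on rhodium while aromatisation is not; CO pressure keeps rhodium coordinatively saturated, which disfavours the η4-vinylallene binding that [4+1] carbonylation needs and speeds capture of the carbene; and the enoate conjugates with the vinylcarbene and, being E, holds CO2Me on the outside of the closing triene. The ring A oxygens are methyl ethers so that no O–H can trap carbene or ketene, and the aldehyde and aryl chloride are inert to [RhCl(CO)2]2 under CO at this temperature.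

Step 8
Reactants: 15 methyl 4-[(3-chloro-5-formyl-4,6-dimethoxy-2-methylbenzoyl)oxy]-6-hydroxy-2,5-dimethylbenzoate
Product: 16 methyl 3-chloro-4-[(3-chloro-5-formyl-4,6-dimethoxy-2-methylbenzoyl)oxy]-6-hydroxy-2,5-dimethylbenzoate
Conditions: SO2Cl2 (1.05 equiv), CH2Cl2, 0 °C to rt, dark
Reagents that add atoms: sulfuryl chloride, O=S(=O)(Cl)Cl
Why: Electrophilic aromatic chlorination of a phenol; C3 is the only aromatic C–H in 15 and is para to the C6 hydroxyl, ring A is fully substituted, and exclusion of light suppresses benzylic radical chlorination.

Step 9
Reactants: 16 methyl 3-chloro-4-[(3-chloro-5-formyl-4,6-dimethoxy-2-methylbenzoyl)oxy]-6-hydroxy-2,5-dimethylbenzoate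
Product: 17 methyl 3-chloro-4-[(3-chloro-5-formyl-4,6-dihydroxy-2-methylbenzoyl)oxy]-6-hydroxy-2,5-dimethylbenzoate (target)
Conditions: BCl3 (excess), CH2Cl2, −78 °C to rt; aq work-up
Reagents that add atoms: none
Why: Chelation-controlled cleavage of aryl methyl ethers ortho to a carbonyl group by BCl3: the C4' ether is activated through the aldehyde and the C6' ether through the aldehyde or the ester carbonyl. The methyl ester and the aryl ester are cleaved much more slowly under these conditions and should survive.

## Compound list

1 | 3,5-dimethoxytoluene | COc1cc(C)cc(OC)c1 | starting material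
2 | (2,6-dimethoxy-4-methylphenyl)lithium | [Li]c1c(OC)cc(C)cc1OC | intermediate
3 | 2,6-dimethoxy-4-methylbenzaldehyde | COc1cc(C)cc(OC)c1C=O | intermediate
4 | 3-chloro-2,6-dimethoxy-4-methylbenzaldehyde | COc1cc(C)c(Cl)c(OC)c1C=O | intermediate
5 | 3-chloro-5-iodo-2,6-dimethoxy-4-methylbenzaldehyde | COc1c(I)c(C)c(Cl)c(OC)c1C=O | intermediate
6 | carbon monoxide | [C-]#[O+] | starting material
7 | 3-chloro-5-formyl-4,6-dimethoxy-2-methylbenzoic acid | OC(=O)c1c(C)c(Cl)c(OC)c(C=O)c1OC | intermediate
8 | methyl (E)-3-methyl-4-oxobut-2-enoate | COC(=O)/C=C(C)/C=O | starting material
9 | 1-propynylmagnesium bromide | CC#C[Mg]Br | starting material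
10 | methyl (E)-4-hydroxy-3-methylhept-2-en-5-ynoate (racemic) | COC(=O)/C=C(C)/C(O)C#CC | intermediate
11 | 3-chloro-5-formyl-4,6-dimethoxy-2-methylbenzoyl chloride | ClC(=O)c1c(C)c(Cl)c(OC)c(C=O)c1OC | intermediate
12 | methyl (E)-4-[(3-chloro-5-formyl-4,6-dimethoxy-2-methylbenzoyl)oxy]-3-methylhept-2-en-5-ynoate (racemic) | COC(=O)/C=C(C)/C(OC(=O)c1c(C)c(Cl)c(OC)c(C=O)c1OC)C#CC | intermediate
13 | methyl (2E,4E)-5-[(3-chloro-5-formyl-4,6-dimethoxy-2-methylbenzoyl)oxy]-3,6-dimethyl-7-oxohepta-2,4,6-trienoate | COC(=O)/C=C(C)/C=C(\C(C)=C=O)OC(=O)c1c(C)c(Cl)c(OC)c(C=O)c1OC | intermediate
14 | methyl 4-[(3-chloro-5-formyl-4,6-dimethoxy-2-methylbenzoyl)oxy]-2,5-dimethyl-6-oxocyclohexa-2,4-diene-1-carboxylate (racemic) | COC(=O)C1C(C)=CC(OC(=O)c2c(C)c(Cl)c(OC)c(C=O)c2OC)=C(C)C1=O | intermediate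
15 | methyl 4-[(3-chloro-5-formyl-4,6-dimethoxy-2-methylbenzoyl)oxy]-6-hydroxy-2,5-dimethylbenzoate | COC(=O)c1c(C)cc(OC(=O)c2c(C)c(Cl)c(OC)c(C=O)c2OC)c(C)c1O | intermediate
16 | methyl 3-chloro-4-[(3-chloro-5-formyl-4,6-dimethoxy-2-methylbenzoyl)oxy]-6-hydroxy-2,5-dimethylbenzoate | COC(=O)c1c(C)c(Cl)c(OC(=O)c2c(C)c(Cl)c(OC)c(C=O)c2OC)c(C)c1O | intermediate
17 | methyl 3-chloro-4-[(3-chloro-5-formyl-4,6-dihydroxy-2-methylbenzoyl)oxy]-6-hydroxy-2,5-dimethylbenzoate | COC(=O)c1c(C)c(Cl)c(OC(=O)c2c(C)c(Cl)c(O)c(C=O)c2O)c(C)c1O | target

## Step count and risks

Total: 9 steps. Longest linear sequence: 8 steps (1, 2, 3, 4, 6, 7, 8, 9, from 3,5-dimethoxytoluene); step 5 is a one-step side branch.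

**Step 7 (key step, proposed new method).** The most likely failure is that the acyloxy group migrates 1,3 to the distal, methyl-bearing alkyne carbon, and the resulting allenyl ester is carbonylated in the [4+1] sense to a cyclopentenone. The alkyl cap stabilises positive charge at that carbon, so this is the intrinsic bias of the substrate. Slow migration of the electron-poor, twisted aroyl group would add to the problem. Fallback with known chemistry: setting out from acid 7, trifluoroacetic anhydride in toluene gives the mixed anhydride 3-chloro-5-formyl-4,6-dimethoxy-2-methylbenzoic trifluoroacetic anhydride F1. This acylates the free 4-hydroxyl of purchased methyl 2,4-dihydroxy-3,6-dimethylbenzoate F2, whose 2-hydroxyl is tied up in a hydrogen bond to the ester. This classical mixed-anhydride depside coupling of a hindered aromatic acid comes back to the route at 15.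

**Step 9.** The sequence may stall after the first demethylation, because the boron phenoxide formed then occupies the aldehyde oxygen that the second ether needs for chelation. Prolonged exposure to force the second cleavage risks chelate-assisted loss of the methyl ester or scission of the depside ester. Fallback: setting out from 16, BCl3 at −78 °C is used only for the first, fast cleavage to the mono-ether methyl 3-chloro-4-[(3-chloro-5-formyl-6-hydroxy-4-methoxy-2-methylbenzoyl)oxy]-6-hydroxy-2,5-dimethylbenzoate F3. F3 is drawn with the C4' ether surviving; the second stage is the same if the other ether survives. The remaining ether is then removed by a mechanistically different reagent, MgI2·OEt2 in toluene, in which magnesium bridges carbonyl and ether oxygen and iodide attacks the methyl group in an SN2 step. This comes back to the route at 17.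

**Step 6.** Acyl transfer from the di-ortho-substituted acid chloride may be slow, and long exposure of 12 to amine base can isomerise the doubly activated carbinol C–H to an allene or a conjugated dienoate. Fallback: setting out from 8 and 9, the addition is run as in step 5 but is not quenched. The bromomagnesium alkoxide of 10, F4, is acylated in the same flask by acid chloride 11 (prepared from 7), so that a charged alkoxide rather than a neutral alcohol attacks the hindered carbonyl and no amine is present. This comes back to the route at 12.

**Step 4.** CO insertion and hydrolysis at the di-ortho-substituted arylpalladium may be slower than protodeiodination, returning the reduced arene. Fallback: setting out from 5, the aldehyde is masked as the acetal 2-(3-chloro-5-iodo-2,6-dimethoxy-4-methylphenyl)-1,3-dioxolane F5 (ethylene glycol, TsOH, toluene, water removal). Iodine–magnesium exchange with i-PrMgCl·LiCl gives [3-chloro-5-(1,3-dioxolan-2-yl)-4,6-dimethoxy-2-methylphenyl]magnesium chloride F6, and CO2 gives 3-chloro-5-(1,3-dioxolan-2-yl)-4,6-dimethoxy-2-methylbenzoic acid F7. Aqueous HCl then removes the acetal, and the sequence comes back to the route at 7.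

## Further compounds

F1 | step 7 | 3-chloro-5-formyl-4,6-dimethoxy-2-methylbenzoic trifluoroacetic anhydride | O=C(OC(=O)C(F)(F)F)c1c(C)c(Cl)c(OC)c(C=O)c1OC
F2 | step 7 | methyl 2,4-dihydroxy-3,6-dimethylbenzoate (purchased) | COC(=O)c1c(C)cc(O)c(C)c1O
F3 | step 9 | methyl 3-chloro-4-[(3-chloro-5-formyl-6-hydroxy-4-methoxy-2-methylbenzoyl)oxy]-6-hydroxy-2,5-dimethylbenzoate | COC(=O)c1c(C)c(Cl)c(OC(=O)c2c(C)c(Cl)c(OC)c(C=O)c2O)c(C)c1O
F4 | step 6 | bromomagnesium (E)-7-methoxy-5-methyl-7-oxohept-5-en-2-yn-4-olate (alkoxide of 10, racemic) | COC(=O)/C=C(C)/C(O[Mg]Br)C#CC
F5 | step 4 | 2-(3-chloro-5-iodo-2,6-dimethoxy-4-methylphenyl)-1,3-dioxolane | COc1c(I)c(C)c(Cl)c(OC)c1C1OCCO1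
F6 | step 4 | [3-chloro-5-(1,3-dioxolan-2-yl)-4,6-dimethoxy-2-methylphenyl]magnesium chloride | COc1c([Mg]Cl)c(C)c(Cl)c(OC)c1C1OCCO1
F7 | step 4 | 3-chloro-5-(1,3-dioxolan-2-yl)-4,6-dimethoxy-2-methylbenzoic acid | OC(=O)c1c(C)c(Cl)c(OC)c(C2OCCO2)c1OC
A1 | alternative 1 | tert-butyl 3-formyl-4-hydroxy-2-methoxy-6-methylbenzoate | CC(C)(C)OC(=O)c1c(C)cc(O)c(C=O)c1OC
A2 | alternative 1 | tert-butyl 2-methoxy-6-methyl-4-(trifluoromethylsulfonyloxy)-3-(trimethylsilyl)benzoate | CC(C)(C)OC(=O)c1c(C)cc(OS(=O)(=O)C(F)(F)F)c([Si](C)(C)C)c1OC
A3 | alternative 2 | methyl 3-chloro-4-[(3-chloro-5-formyl-4,6-dimethoxy-2-methylbenzoyl)oxy]-6-hydroxy-2,5-dimethylbenzoate | COC(=O)c1c(C)c(Cl)c(OC(=O)c2c(C)c(Cl)c(OC)c(C=O)c2OC)c(C)c1O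
A4 | alternative 2 | methyl 3-chloro-4,6-dihydroxy-2,5-dimethylbenzoate | COC(=O)c1c(C)c(Cl)c(O)c(C)c1O
A5 | alternative 3 | methyl 3-chloro-4-[(2,4-dihydroxy-6-methylbenzoyl)oxy]-6-hydroxy-2,5-dimethylbenzoate | COC(=O)c1c(C)c(Cl)c(OC(=O)c2c(C)cc(O)cc2O)c(C)c1O
A6 | alternative 3 | methyl 3-chloro-6-hydroxy-2,5-dimethyl-4-[(3,5,7-trioxooctanoyl)oxy]benzoate | COC(=O)c1c(C)c(Cl)c(OC(=O)CC(=O)CC(=O)CC(C)=O)c(C)c1O
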